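**Plan**

1. Locants: chroman O1–C8a (arene = ring A, pyran = ring B); side chain C1'–C13' counted from C2, so C8' is the CH(CH3) centre and C9' the ketone carbon.
2. Enabling feature: the sp3 stereocentre C8' lies directly beside the oxidised carbon C9', so both can be carried as boron-bearing carbons; C7'–C8' and C8'–C9' become two successive carbenoid insertions into a C–B bond, and C9'=O is a C–B bond oxidised twice.
3. Retrosynthetic cuts, in order: O–Si; C9'=O; C8'–C9'; C7'–C8'; C6'–C7'; C5'–C6'; C5'–O (allylic oxidation of a prenyl end); O1–C8a; C4–C4a, which leads back to (R)-linalool and a bromo-iodo-cresol silyl ether.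
4. Forward: ring A is prepared as the dihalide and joined to linalool at C4–C4a (B-alkyl Suzuki coupling), ring B is closed at O1–C8a (Pd etherification), and the chain then grows C5' → C6' → C7' → C8' → C9'–C13' at boron.
5. Stereochemistry: C2 comes from (R)-linalool (its C–O bond is never broken); 3'E from E-selective SeO2 oxidation of the gem-dimethyl terminus; C8' from (+)-sparteine-directed lithiation followed by a stereospecific 1,2-migration (reagent control).

Key step: step 12

Remark: commercial (R)-(−)-linalool of high enantiomeric purity is assumed; the configuration at C9' in 26 is without consequence because C9' becomes the carbonyl carbon.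

**Route**

Step 1
Reactants: 1 4-amino-3-methylphenol
Product: 2 2-methyl-4-[(triisopropylsilyl)oxy]aniline
Conditions: TIPSCl, imidazole, DMF, 0 °C to rt
Reagents that add atoms: chlorotriisopropylsilane, CC(C)[Si](Cl)(C(C)C)C(C)C
Why: Imidazole-promoted silylation should be selective for the phenol oxygen (any N–Si bond is hydrolysed on work-up), and the bulky silyl ether masks the future chromanol against the organolithium and oxidation steps.

Step 2
Reactants: 2 2-methyl-4-[(triisopropylsilyl)oxy]aniline
Product: 3 2-iodo-6-methyl-4-[(triisopropylsilyl)oxy]aniline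
Conditions: NIS, MeCN, 0 °C, dark
Reagents that add atoms: N-iodosuccinimide, O=C1CCC(=O)N1I
Why: Electrophilic aromatic iodination should go ortho to the amino group, the strongest donor, at the only free position ortho or para to nitrogen.

Step 3
Reactants: 3 2-iodo-6-methyl-4-[(triisopropylsilyl)oxy]aniline
Product: 5 (4-bromo-3-iodo-5-methylphenoxy)triisopropylsilane, via arenediazonium bromide 4 (not isolated)
Conditions: t-BuONO, CuBr2, MeCN, 0 to 60 °C
Reagents that add atoms: copper dibromide, Br[Cu]Br
Why: Non-aqueous Sandmeyer bromination (alkyl nitrite, CuBr2) should replace the diazotised amino group by bromine without touching the aryl iodide or the silyl ether, which places Br between CH3 and I.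

Step 4
Reactants: 6 (R)-(−)-linalool, 5 (4-bromo-3-iodo-5-methylphenoxy)triisopropylsilane
Product: 8 (3R)-1-[2-bromo-3-methyl-5-(triisopropylsilyloxy)phenyl]-3,7-dimethyloct-6-en-3-ol, via B-alkyl-9-BBN adduct 7 (not isolated)
Conditions: 9-BBN, THF, 0 °C to rt; then 5, PdCl2(dppf) (5 mol %), aq. K3PO4, DMF, rt
Reagents that add atoms: none
Why: 9-BBN should hydroborate only the monosubstituted vinyl group of 6, and the B-alkyl Suzuki–Miyaura coupling should occur at the C–I bond, which adds oxidatively far faster than the flanked C–Br bond, so that C4–C4a forms while the carbinol stereocentre is untouched.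

Step 5
Reactants: 8 (3R)-1-[2-bromo-3-methyl-5-(triisopropylsilyloxy)phenyl]-3,7-dimethyloct-6-en-3-ol
Product: 9 (2R)-2,8-dimethyl-2-(4-methylpent-3-en-1-yl)-6-(triisopropylsilyloxy)chromane
Conditions: Pd(OAc)2 (5 mol %), 2-(di-tert-butylphosphino)-1,1'-binaphthyl, Cs2CO3, toluene, 80 °C
Reagents that add atoms: none
Why: Intramolecular Pd-catalysed aryl etherification (Buchwald–Hartwig C–O coupling) should close ring B at O1–C8a, since the tertiary alkoxide has no hydrogen for beta-hydride elimination, and C2 keeps the linalool configuration because its C–O bond is not broken.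

Step 6
Reactants: 9 (2R)-2,8-dimethyl-2-(4-methylpent-3-en-1-yl)-6-(triisopropylsilyloxy)chromane
Product: 10 (2E)-2-methyl-5-[(2R)-2,8-dimethyl-6-(triisopropylsilyloxy)chroman-2-yl]pent-2-en-1-ol
Conditions: SeO2 (cat.), t-BuOOH, salicylic acid (cat.), CH2Cl2, 0 °C to rt
Reagents that add atoms: selenium dioxide, O=[Se]=O (oxygen carrier); tert-butyl hydroperoxide, CC(C)(C)OO (stoichiometric oxidant)
Why: Riley allylic oxidation (ene reaction, then [2,3]-sigmatropic shift) should hydroxylate the (E)-methyl group of the gem-dimethyl alkene selectively, which fixes the 3'E geometry and makes C5' the new handle.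

Step 7
Reactants: 10 (2E)-2-methyl-5-[(2R)-2,8-dimethyl-6-(triisopropylsilyloxy)chroman-2-yl]pent-2-en-1-ol
Product: 11 (2R)-2-[(3E)-5-bromo-4-methylpent-3-en-1-yl]-2,8-dimethyl-6-(triisopropylsilyloxy)chromane
Conditions: CBr4, PPh3, CH2Cl2, 0 °C
Reagents that add atoms: carbon tetrabromide, BrC(Br)(Br)Br
Why: The Appel reaction should convert the primary allylic alcohol into the bromide by SN2 displacement of the oxyphosphonium group, without allylic shift or loss of alkene geometry.

Step 8
Reactants: 11 (2R)-2-[(3E)-5-bromo-4-methylpent-3-en-1-yl]-2,8-dimethyl-6-(triisopropylsilyloxy)chromane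
Product: 12 pinacol [(3E)-3-methyl-6-[(2R)-2,8-dimethyl-6-(triisopropylsilyloxy)chroman-2-yl]hex-3-en-1-yl]boronate
Conditions: CH2(Bpin)2, NaOt-Bu, THF, rt; then 11, 0 °C to rt
Reagents that add atoms: bis(pinacolato)borylmethane, CC1(C)OB(CB2OC(C)(C)C(C)(C)O2)OC1(C)C
Why: Alkoxide-promoted deborylative alkylation of the geminal bis(boronate) should deliver a boryl-stabilised CH2 nucleophile that displaces the primary allylic bromide in the SN2 sense, adding C6' with a C–B bond already in place.

Step 9
Reactants: 12 pinacol [(3E)-3-methyl-6-[(2R)-2,8-dimethyl-6-(triisopropylsilyloxy)chroman-2-yl]hex-3-en-1-yl]boronate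
Product: 14 pinacol [(4E)-4-methyl-7-[(2R)-2,8-dimethyl-6-(triisopropylsilyloxy)chroman-2-yl]hept-4-en-1-yl]boronate, via chloromethyl boronate complex 13 (not isolated)
Conditions: BrCH2Cl, n-BuLi, THF, −78 °C to rt
Reagents that add atoms: bromochloromethane, ClCBr
Why: Matteson homologation with chloromethyllithium generated in the flask should insert C7' into the C–B bond through boronate 13 and a 1,2-shift with loss of chloride.

Step 10
Reactants: 15 2,4,6-triisopropylbenzoic acid, 16 iodoethane
Product: 17 ethyl 2,4,6-triisopropylbenzoate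
Conditions: K2CO3, DMF, rt
Reagents that add atoms: none
Why: SN2 O-alkylation of the hindered carboxylate should give the ester whose shielded carbonyl withstands s-BuLi and directs the alpha-lithiation.

Step 11
Reactants: 15 2,4,6-triisopropylbenzoic acid, 18 5-bromo-2-methylpent-2-ene
Product: 19 4-methylpent-3-en-1-yl 2,4,6-triisopropylbenzoate
Conditions: K2CO3, DMF, 50 °C
Reagents that add atoms: none
Why: SN2 O-alkylation of the carboxylate by the primary homoallylic bromide should give the ester that later serves as the C9'–C13' carbenoid precursor.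

Step 12
Reactants: 17 ethyl 2,4,6-triisopropylbenzoate, 14 pinacol [(4E)-4-methyl-7-[(2R)-2,8-dimethyl-6-(triisopropylsilyloxy)chroman-2-yl]hept-4-en-1-yl]boronate
Product: 22 pinacol [(2S,6E)-6-methyl-9-[(2R)-2,8-dimethyl-6-(triisopropylsilyloxy)chroman-2-yl]non-6-en-2-yl]boronate, via lithiated benzoate 20 (not isolated), via boronate complex 21 (not isolated)
Conditions: 17, s-BuLi, (+)-sparteine, Et2O, −78 °C, 5 h; then 14, −78 °C, 1 h; then 35 °C, 12 h
Reagents that add atoms: none
Why: s-BuLi/(+)-sparteine should remove the pro-R alpha-oxygen proton of 17 to give the configurationally stable (R)-lithiated benzoate 20, which adds to the boron of 14 with retention at carbon to give the tetracoordinate boronate 21; on warming, the C7' alkyl group migrates from boron to C8' anti-periplanar to the departing triisopropylbenzoate (1,2-metallate rearrangement with inversion at C8'), which forms the C7'–C8' bond. The closest known reaction type is lithiation–borylation, a reagent-controlled Matteson-type homologation that is established for primary alkyl pinacol boronates and ethyl triisopropylbenzoate. No ring is closed in this step. The new stereocentre C8' (S) is controlled only by the sparteine enantiomer (retention on boronate formation, inversion on migration) and so does not depend on the remote C2 centre. The step needs attack at boron only and migration of carbon instead of a pinacol oxygen: 14 offers no other electrophilic site at −78 °C (aryl silyl ether, chroman ether and trisubstituted alkenes are inert to the hindered carbenoid), and alkyl groups migrate far faster than the diol oxygen when a benzoate leaves. The resulting C8'–B bond is the handle for the next insertion, which builds C9' without ever placing base next to the future ketone.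

Step 13
Reactants: 19 4-methylpent-3-en-1-yl 2,4,6-triisopropylbenzoate, 22 pinacol [(2S,6E)-6-methyl-9-[(2R)-2,8-dimethyl-6-(triisopropylsilyloxy)chroman-2-yl]non-6-en-2-yl]boronate
Product: 26 (2R)-2-[(3E,8S,9R)-9-hydroxy-4,8,12-trimethyltrideca-3,11-dien-1-yl]-2,8-dimethyl-6-(triisopropylsilyloxy)chromane, via lithiated benzoate 23 (not isolated), via boronate complex 24 (not isolated), via boronic ester 25 (not isolated)
Conditions: 19, s-BuLi, (−)-sparteine, Et2O, −78 °C, 5 h; then 22, −78 to 35 °C; then NaBO3·4H2O, THF/H2O, rt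
Reagents that add atoms: sodium perborate, [Na+].[O-]OB=O
Why: A second lithiation–borylation should insert C9' into the C8'–B bond with retention at the migrating C8' (the C9' configuration set by (−)-sparteine is immaterial), and perborate oxidation of boronic ester 25 should give the alcohol with retention.

Step 14
Reactants: 26 (2R)-2-[(3E,8S,9R)-9-hydroxy-4,8,12-trimethyltrideca-3,11-dien-1-yl]-2,8-dimethyl-6-(triisopropylsilyloxy)chromane
Product: 27 (2R)-2,8-dimethyl-2-[(3E,8S)-4,8,12-trimethyl-9-oxotrideca-3,11-dien-1-yl]-6-(triisopropylsilyloxy)chromane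
Conditions: Dess–Martin periodinane, NaHCO3, CH2Cl2, 0 °C to rt
Reagents that add atoms: none
Why: Dess–Martin oxidation under bicarbonate buffer should give the beta,gamma-unsaturated ketone under non-enolising conditions, so that C8' is not epimerised and the C11' alkene does not move into conjugation.

Step 15
Reactants: 27 (2R)-2,8-dimethyl-2-[(3E,8S)-4,8,12-trimethyl-9-oxotrideca-3,11-dien-1-yl]-6-(triisopropylsilyloxy)chromane
Product: 28 (2R)-2,8-dimethyl-2-[(3E,8S)-4,8,12-trimethyl-9-oxotrideca-3,11-dien-1-yl]chroman-6-ol (CNP0280076.1)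
Conditions: TBAF, AcOH (1:1), THF, 0 °C
Reagents that add atoms: none
Why: Fluoride cleavage of the aryl silyl ether, buffered with acetic acid so that the medium cannot enolise the ketone, should release the chromanol and complete the target.

**Compound list**

1 | 4-amino-3-methylphenol | Cc1cc(O)ccc1N | starting material
2 | 2-methyl-4-[(triisopropylsilyl)oxy]aniline | Cc1cc(O[Si](C(C)C)(C(C)C)C(C)C)ccc1N | intermediate
3 | 2-iodo-6-methyl-4-[(triisopropylsilyl)oxy]aniline | Cc1cc(O[Si](C(C)C)(C(C)C)C(C)C)cc(I)c1N | intermediate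
4 | 2-iodo-6-methyl-4-[(triisopropylsilyl)oxy]benzenediazonium bromide | Cc1cc(O[Si](C(C)C)(C(C)C)C(C)C)cc(I)c1[N+]#N.[Br-] | intermediate (not isolated)
5 | (4-bromo-3-iodo-5-methylphenoxy)triisopropylsilane | Cc1cc(O[Si](C(C)C)(C(C)C)C(C)C)cc(I)c1Br | intermediate
6 | (R)-(−)-linalool, (3R)-3,7-dimethylocta-1,6-dien-3-ol | CC(C)=CCC[C@@](C)(O)C=C | starting material
7 | (3S)-1-(9-borabicyclo[3.3.1]nonan-9-yl)-3,7-dimethyloct-6-en-3-ol (same spatial arrangement as 6; the descriptor changes with the priorities) | CC(C)=CCC[C@@](C)(O)CCB1C2CCCC1CCC2 | intermediate (not isolated)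
8 | (3R)-1-[2-bromo-3-methyl-5-(triisopropylsilyloxy)phenyl]-3,7-dimethyloct-6-en-3-ol | CC(C)=CCC[C@@](C)(O)CCc1cc(O[Si](C(C)C)(C(C)C)C(C)C)cc(C)c1Br | intermediate
9 | (2R)-2,8-dimethyl-2-(4-methylpent-3-en-1-yl)-6-(triisopropylsilyloxy)chromane | CC(C)=CCC[C@]1(C)CCc2cc(O[Si](C(C)C)(C(C)C)C(C)C)cc(C)c2O1 | intermediate
10 | (2E)-2-methyl-5-[(2R)-2,8-dimethyl-6-(triisopropylsilyloxy)chroman-2-yl]pent-2-en-1-ol | OC/C(C)=C/CC[C@]1(C)CCc2cc(O[Si](C(C)C)(C(C)C)C(C)C)cc(C)c2O1 | intermediate
11 | (2R)-2-[(3E)-5-bromo-4-methylpent-3-en-1-yl]-2,8-dimethyl-6-(triisopropylsilyloxy)chromane | BrC/C(C)=C/CC[C@]1(C)CCc2cc(O[Si](C(C)C)(C(C)C)C(C)C)cc(C)c2O1 | intermediate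
12 | pinacol [(3E)-3-methyl-6-[(2R)-2,8-dimethyl-6-(triisopropylsilyloxy)chroman-2-yl]hex-3-en-1-yl]boronate | CC1(C)OB(CC/C(C)=C/CC[C@]2(C)CCc3cc(O[Si](C(C)C)(C(C)C)C(C)C)cc(C)c3O2)OC1(C)C | intermediate
13 | lithium (chloromethyl)boronate complex of 12 | [Li+].ClC[B-]1(CC/C(C)=C/CC[C@]2(C)CCc3cc(O[Si](C(C)C)(C(C)C)C(C)C)cc(C)c3O2)OC(C)(C)C(C)(C)O1 | intermediate (not isolated)
14 | pinacol [(4E)-4-methyl-7-[(2R)-2,8-dimethyl-6-(triisopropylsilyloxy)chroman-2-yl]hept-4-en-1-yl]boronate | CC1(C)OB(CCC/C(C)=C/CC[C@]2(C)CCc3cc(O[Si](C(C)C)(C(C)C)C(C)C)cc(C)c3O2)OC1(C)C | intermediate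
15 | 2,4,6-triisopropylbenzoic acid | OC(=O)c1c(C(C)C)cc(C(C)C)cc1C(C)C | starting material
16 | iodoethane | CCI | starting material
17 | ethyl 2,4,6-triisopropylbenzoate | CCOC(=O)c1c(C(C)C)cc(C(C)C)cc1C(C)C | intermediate
18 | 5-bromo-2-methylpent-2-ene | CC(C)=CCCBr | starting material
19 | 4-methylpent-3-en-1-yl 2,4,6-triisopropylbenzoate | CC(C)=CCCOC(=O)c1c(C(C)C)cc(C(C)C)cc1C(C)C | intermediate
20 | (R)-1-lithioethyl 2,4,6-triisopropylbenzoate (as its (+)-sparteine complex) | C[C@@H]([Li])OC(=O)c1c(C(C)C)cc(C(C)C)cc1C(C)C | intermediate (not isolated)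
21 | lithium boronate complex of 20 and 14 | [Li+].C[C@H](OC(=O)c1c(C(C)C)cc(C(C)C)cc1C(C)C)[B-]2(CCC/C(C)=C/CC[C@]3(C)CCc4cc(O[Si](C(C)C)(C(C)C)C(C)C)cc(C)c4O3)OC(C)(C)C(C)(C)O2 | intermediate (not isolated)
22 | pinacol [(2S,6E)-6-methyl-9-[(2R)-2,8-dimethyl-6-(triisopropylsilyloxy)chroman-2-yl]non-6-en-2-yl]boronate (boron on C8') | CC1(C)OB(OC1(C)C)[C@@H](C)CCC/C(C)=C/CC[C@]2(C)CCc3cc(O[Si](C(C)C)(C(C)C)C(C)C)cc(C)c3O2 | intermediate
23 | (S)-1-lithio-4-methylpent-3-en-1-yl 2,4,6-triisopropylbenzoate (as its (−)-sparteine complex) | CC(C)=CC[C@H]([Li])OC(=O)c1c(C(C)C)cc(C(C)C)cc1C(C)C | intermediate (not isolated)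
24 | lithium boronate complex of 23 and 22 | [Li+].CC(C)=CC[C@@H](OC(=O)c1c(C(C)C)cc(C(C)C)cc1C(C)C)[B-]2(OC(C)(C)C(C)(C)O2)[C@@H](C)CCC/C(C)=C/CC[C@]3(C)CCc4cc(O[Si](C(C)C)(C(C)C)C(C)C)cc(C)c4O3 | intermediate (not isolated)
25 | (2R)-2-[(3E,8S,9R)-4,8,12-trimethyl-9-(4,4,5,5-tetramethyl-1,3,2-dioxaborolan-2-yl)trideca-3,11-dien-1-yl]-2,8-dimethyl-6-(triisopropylsilyloxy)chromane | CC(C)=CC[C@@H](B1OC(C)(C)C(C)(C)O1)[C@@H](C)CCC/C(C)=C/CC[C@]2(C)CCc3cc(O[Si](C(C)C)(C(C)C)C(C)C)cc(C)c3O2 | intermediate (not isolated)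
26 | (2R)-2-[(3E,8S,9R)-9-hydroxy-4,8,12-trimethyltrideca-3,11-dien-1-yl]-2,8-dimethyl-6-(triisopropylsilyloxy)chromane | CC(C)=CC[C@@H](O)[C@@H](C)CCC/C(C)=C/CC[C@]1(C)CCc2cc(O[Si](C(C)C)(C(C)C)C(C)C)cc(C)c2O1 | intermediate
27 | (2R)-2,8-dimethyl-2-[(3E,8S)-4,8,12-trimethyl-9-oxotrideca-3,11-dien-1-yl]-6-(triisopropylsilyloxy)chromane | CC(C)=CCC(=O)[C@@H](C)CCC/C(C)=C/CC[C@]1(C)CCc2cc(O[Si](C(C)C)(C(C)C)C(C)C)cc(C)c2O1 | intermediate
28 | (2R)-2,8-dimethyl-2-[(3E,8S)-4,8,12-trimethyl-9-oxotrideca-3,11-dien-1-yl]chroman-6-ol | CC(C)=CCC(=O)[C@@H](C)CCC/C(C)=C/CC[C@]1(C)CCc2cc(O)cc(C)c2O1 | target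

**Count**

Total steps: 15. Longest linear sequence: 13 steps (1 to 28 through steps 1–9 and 12–15).

**Steps most likely to fail**

1. Step 13. Boronate formation between the hindered secondary boronic ester and the hindered carbenoid may be slow, and deprotonation of 19 at the allylic CH2 may compete with alpha-lithiation. The fallback builds C9' as an aldehyde and brings in C10'–C13' as a vinyl nucleophile. It sets out from 22: Matteson homologation with LiCHCl2 (CH2Cl2, n-BuLi, THF, −100 °C; then ZnCl2) would give the alpha-chloro boronic ester (2R)-2-[(3E,8S)-9-chloro-4,8-dimethyl-9-(4,4,5,5-tetramethyl-1,3,2-dioxaborolan-2-yl)non-3-en-1-yl]-2,8-dimethyl-6-(triisopropylsilyloxy)chromane F1. Oxidation (NaBO3·4H2O, THF/H2O) would give the aldehyde (2S,6E)-2,6-dimethyl-9-[(2R)-2,8-dimethyl-6-(triisopropylsilyloxy)chroman-2-yl]non-6-enal F2. Corey–Chaykovsky methylenation (trimethylsulfonium iodide, n-BuLi, THF, −10 °C) would give the terminal epoxide 2-[(2S,6E)-6-methyl-9-[(2R)-2,8-dimethyl-6-(triisopropylsilyloxy)chroman-2-yl]non-6-en-2-yl]oxirane F3. Opening at the CH2 terminus with (2-methylprop-1-en-1-yl)magnesium bromide and CuI (cat.) in THF at −30 °C comes back to the route at 26, as a mixture of C9' epimers that converge at 27.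

2. Step 5. Reductive elimination of the C–O bond from the electron-rich, doubly ortho-substituted arylpalladium alkoxide may be slower than protodebromination. The fallback places the oxygen on C8a first and closes ring B from the arene side. It sets out from 8: Pd-catalysed hydroxylation (Pd2(dba)3, t-BuXPhos, KOH, dioxane/H2O, 100 °C, with loss of the silyl ether) should give the hydroquinone 2-[(3R)-3-hydroxy-3,7-dimethyloct-6-en-1-yl]-6-methylbenzene-1,4-diol F4. Acid-mediated ring closure (camphorsulfonic acid, toluene, 60 °C, under argon) should give (2R)-2,8-dimethyl-2-(4-methylpent-3-en-1-yl)chroman-6-ol F5. By analogy with the ring closure of tocopherylhydroquinones, this is expected to run with retention, because the carbinol oxygen adds ipso at the protonated ring carbon C8a and the phenolic oxygen leaves as water; this stereochemical course is recalled from the vitamin E literature and would have to be confirmed on F5. Silylation of F5 (TIPSCl, imidazole, DMF) comes back to the route at 9.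

3. Step 12. Incomplete enantiodiscrimination in the sparteine-mediated deprotonation would appear as the C8' epimer of 22, which is hard to remove because the two stereocentres are remote. The fallback moves the enantio-determining event out of the coupling into an isolable reagent. It sets out from 17: lithiation (s-BuLi, (+)-sparteine, Et2O, −78 °C) and quench with Me3SnCl would give (R)-1-(trimethylstannyl)ethyl 2,4,6-triisopropylbenzoate F6, whose enantiomeric purity can be raised by recrystallisation. Tin–lithium exchange (n-BuLi, Et2O, −78 °C, retention) regenerates 20 without diamine, and addition of 14 with warming as in step 12 comes back to the route at 22.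

**Further compounds**

F1 | step 13 | (2R)-2-[(3E,8S)-9-chloro-4,8-dimethyl-9-(4,4,5,5-tetramethyl-1,3,2-dioxaborolan-2-yl)non-3-en-1-yl]-2,8-dimethyl-6-(triisopropylsilyloxy)chromane (C9' epimers) | ClC(B1OC(C)(C)C(C)(C)O1)[C@@H](C)CCC/C(C)=C/CC[C@]2(C)CCc3cc(O[Si](C(C)C)(C(C)C)C(C)C)cc(C)c3O2
F2 | step 13 | (2S,6E)-2,6-dimethyl-9-[(2R)-2,8-dimethyl-6-(triisopropylsilyloxy)chroman-2-yl]non-6-enal | O=C[C@@H](C)CCC/C(C)=C/CC[C@]1(C)CCc2cc(O[Si](C(C)C)(C(C)C)C(C)C)cc(C)c2O1
F3 | step 13 | 2-[(2S,6E)-6-methyl-9-[(2R)-2,8-dimethyl-6-(triisopropylsilyloxy)chroman-2-yl]non-6-en-2-yl]oxirane (epimers at the oxirane carbon) | C1OC1[C@@H](C)CCC/C(C)=C/CC[C@]2(C)CCc3cc(O[Si](C(C)C)(C(C)C)C(C)C)cc(C)c3O2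
F4 | step 5 | 2-[(3R)-3-hydroxy-3,7-dimethyloct-6-en-1-yl]-6-methylbenzene-1,4-diol | CC(C)=CCC[C@@](C)(O)CCc1cc(O)cc(C)c1O
F5 | step 5 | (2R)-2,8-dimethyl-2-(4-methylpent-3-en-1-yl)chroman-6-ol | CC(C)=CCC[C@]1(C)CCc2cc(O)cc(C)c2O1
F6 | step 12 | (R)-1-(trimethylstannyl)ethyl 2,4,6-triisopropylbenzoate | C[C@@H]([Sn](C)(C)C)OC(=O)c1c(C(C)C)cc(C(C)C)cc1C(C)C
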